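The dioxane ring is closed at the aryl–oxygen bond between O1 of the benzodioxane (the oxygen on the CH2OH-bearing carbon) and C4' of ring B. The key step exploits that C4' lies para to C1', the carbon that later carries ring C: with a formyl group at C1', a fluoride at C4' is open to SNAr. In one operation the phenoxide of 4-fluoro-3-hydroxybenzaldehyde opens an enantiopure cis-epoxide at its benzylic carbon with inversion, and the alkoxide so released displaces the fluoride, giving the trans-benzodioxane with both stereocentres. A Claisen–Schmidt/Algar–Flynn–Oyamada sequence then builds the flavonol on the aldehyde.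

Key step: step 4

Remark: primed numbers (C1', C3', C4') refer to ring B in flavonoid numbering; O1, C2, C3, O4, C4a and C8a are the benzodioxane atoms. The target is (2R,3R) at the benzodioxane. All hydroxyl groups that must be masked travel as benzyl ethers and are freed together in the last step.

Step 1
Reactants: 1 1-(benzyloxy)-4-bromo-2-methoxybenzene; 2 benzyl propargyl ether
Product: 3 1-(benzyloxy)-4-[3-(benzyloxy)prop-1-yn-1-yl]-2-methoxybenzene
Conditions: Pd(PhCN)2Cl2 (3 mol %), P(t-Bu)3 (6 mol %), CuI (2 mol %), i-Pr2NH, dioxane, rt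
Reagents that add atoms: none
Why: Sonogashira coupling, in which the electron-rich tri-tert-butylphosphine palladium catalyst should insert into the electron-rich aryl bromide at room temperature while the propargylic ether stays inert.

Step 2
Reactants: 3 1-(benzyloxy)-4-[3-(benzyloxy)prop-1-yn-1-yl]-2-methoxybenzene
Product: 4 1-(benzyloxy)-4-[(1Z)-3-(benzyloxy)prop-1-en-1-yl]-2-methoxybenzene
Conditions: H2 (1 atm), Pd/CaCO3 poisoned with Pb(OAc)2 (Lindlar catalyst), quinoline, EtOAc, rt
Reagents that add atoms: none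
Why: Lindlar semihydrogenation, in which syn delivery of hydrogen on the poisoned surface should give the Z-alkene and stop there, with the benzyl ethers untouched on this catalyst.

Step 3
Reactants: 4 1-(benzyloxy)-4-[(1Z)-3-(benzyloxy)prop-1-en-1-yl]-2-methoxybenzene
Product: 5 (2S,3R)-2-[4-(benzyloxy)-3-methoxyphenyl]-3-[(benzyloxy)methyl]oxirane
Conditions: (S,S)-[N,N'-bis(3,5-di-tert-butylsalicylidene)cyclohexane-1,2-diaminato]MnCl (chloride of trivalent manganese, 5 mol %), 4-phenylpyridine N-oxide (20 mol %), aq. NaOCl buffered to pH 11.3, CH2Cl2, 0 °C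
Reagents that add atoms: sodium hypochlorite, [Na+].[O-]Cl
Why: Jacobsen–Katsuki epoxidation of a cis-disubstituted aryl alkene, the best substrate class for this catalyst: side-on approach to the oxo-manganese salen species, steered by the (S,S)-diamine backbone, should deliver oxygen to the face that gives the (2S,3R)-cis-epoxide (the sense known for cis-β-methylstyrene and indene), and the buffered basic medium protects the acid-sensitive electron-rich epoxide.

Step 4
Reactants: 5 (2S,3R)-2-[4-(benzyloxy)-3-methoxyphenyl]-3-[(benzyloxy)methyl]oxirane; 6 4-fluoro-3-hydroxybenzaldehyde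
Product: 8 (2R,3R)-3-[4-(benzyloxy)-3-methoxyphenyl]-2-[(benzyloxy)methyl]-2,3-dihydro-1,4-benzodioxine-6-carbaldehyde, via fluoro alcohol 7 (not isolated)
Conditions: Cs2CO3 (2.5 equiv), DMF, 70 °C then 110 °C
Reagents that add atoms: none
Why: Domino epoxide opening–SNAr: the caesium phenoxide of 6 attacks the benzylic carbon of cis-epoxide 5 in an SN2 (anti) opening, and the secondary alkoxide of 7 then adds to C4' of the fluoroarene, giving a Meisenheimer adduct stabilised by the para formyl group, and expels fluoride. The closest known reaction types are the base-mediated opening of aryl epoxides by phenoxides and the intramolecular SNAr etherification that gives 1,4-benzodioxanes. The dioxane ring closes by a 6-exo-trig addition–elimination at the aromatic carbon, forming the O1–C8a bond. C3 is set by inversion of the S benzylic centre of 5, and C2 keeps the R configuration of the epoxide because its C–O bond is never broken, so the cis-epoxide maps onto the trans-(2R,3R) product. The step needs attack at the benzylic rather than the other epoxide carbon, which benzylic activation and the inductively deactivating CH2OBn neighbour both favour, and it needs substitution at C4' only, the sole ring carbon that bears a leaving group para to the aldehyde.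

Step 5
Reactants: 8 (2R,3R)-3-[4-(benzyloxy)-3-methoxyphenyl]-2-[(benzyloxy)methyl]-2,3-dihydro-1,4-benzodioxine-6-carbaldehyde; 9 1-[2,4-bis(benzyloxy)-6-hydroxyphenyl]ethan-1-one
Product: 11 5,7-bis(benzyloxy)-2-{(2R,3R)-3-[4-(benzyloxy)-3-methoxyphenyl]-2-[(benzyloxy)methyl]-2,3-dihydro-1,4-benzodioxin-6-yl}-3-hydroxy-4H-chromen-4-one, via chalcone 10 (not isolated)
Conditions: KOH (50% aq.), EtOH–THF, rt; then H2O2 (30% aq.), 0 °C to rt
Reagents that add atoms: hydrogen peroxide, OO
Why: Claisen–Schmidt condensation of the methyl ketone of 9 with the non-enolisable aldehyde 8 should give the E-chalcone 10, which under alkaline H2O2 undergoes the Algar–Flynn–Oyamada oxidative cyclisation (phenoxide closure at the β-carbon with hydroxylation at the α-carbon, then dehydrogenation) to the flavonol, while the two dioxane stereocentres bear no acidic hydrogen and stay untouched.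

Step 6
Reactants: 11 5,7-bis(benzyloxy)-2-{(2R,3R)-3-[4-(benzyloxy)-3-methoxyphenyl]-2-[(benzyloxy)methyl]-2,3-dihydro-1,4-benzodioxin-6-yl}-3-hydroxy-4H-chromen-4-one
Product: 12 2,3-dehydrosilybin A
Conditions: H2 (1 atm), Pd(OH)2/C, THF–MeOH, rt
Reagents that add atoms: none
Why: Catalytic hydrogenolysis should remove the three aryl benzyl ethers and the primary benzyl ether, while the flavonol C2=C3 bond is not reduced and the cyclic benzylic C3–O4 bond of the benzodioxane is cleaved far more slowly than O-benzyl groups, so neither stereocentre is touched.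

Compound list
1 | 1-(benzyloxy)-4-bromo-2-methoxybenzene | COc1cc(Br)ccc1OCc1ccccc1 | starting material
2 | benzyl propargyl ether, [(prop-2-yn-1-yloxy)methyl]benzene | C#CCOCc1ccccc1 | starting material
3 | 1-(benzyloxy)-4-[3-(benzyloxy)prop-1-yn-1-yl]-2-methoxybenzene | COc1cc(C#CCOCc2ccccc2)ccc1OCc1ccccc1 | intermediate
4 | 1-(benzyloxy)-4-[(1Z)-3-(benzyloxy)prop-1-en-1-yl]-2-methoxybenzene | COc1cc(/C=C\COCc2ccccc2)ccc1OCc1ccccc1 | intermediate
5 | (2S,3R)-2-[4-(benzyloxy)-3-methoxyphenyl]-3-[(benzyloxy)methyl]oxirane (cis) | COc1cc([C@@H]2O[C@@H]2COCc2ccccc2)ccc1OCc1ccccc1 | intermediate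
6 | 4-fluoro-3-hydroxybenzaldehyde | O=Cc1ccc(F)c(O)c1 | starting material
7 | 3-{[(1R,2R)-3-(benzyloxy)-1-[4-(benzyloxy)-3-methoxyphenyl]-2-hydroxypropyl]oxy}-4-fluorobenzaldehyde (fluoro alcohol) | COc1cc([C@@H](Oc2cc(C=O)ccc2F)[C@H](O)COCc2ccccc2)ccc1OCc1ccccc1 | intermediate
8 | (2R,3R)-3-[4-(benzyloxy)-3-methoxyphenyl]-2-[(benzyloxy)methyl]-2,3-dihydro-1,4-benzodioxine-6-carbaldehyde (trans) | COc1cc([C@H]2Oc3cc(C=O)ccc3O[C@@H]2COCc2ccccc2)ccc1OCc1ccccc1 | intermediate
9 | 1-[2,4-bis(benzyloxy)-6-hydroxyphenyl]ethan-1-one (2'-hydroxy-4',6'-bis(benzyloxy)acetophenone) | CC(=O)c1c(O)cc(OCc2ccccc2)cc1OCc1ccccc1 | starting material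
10 | (2E)-1-[2,4-bis(benzyloxy)-6-hydroxyphenyl]-3-{(2R,3R)-3-[4-(benzyloxy)-3-methoxyphenyl]-2-[(benzyloxy)methyl]-2,3-dihydro-1,4-benzodioxin-6-yl}prop-2-en-1-one (chalcone) | COc1cc([C@H]2Oc3cc(/C=C/C(=O)c4c(O)cc(OCc5ccccc5)cc4OCc4ccccc4)ccc3O[C@@H]2COCc2ccccc2)ccc1OCc1ccccc1 | intermediate
11 | 5,7-bis(benzyloxy)-2-{(2R,3R)-3-[4-(benzyloxy)-3-methoxyphenyl]-2-[(benzyloxy)methyl]-2,3-dihydro-1,4-benzodioxin-6-yl}-3-hydroxy-4H-chromen-4-one | COc1cc([C@H]2Oc3cc(-c4oc5cc(OCc6ccccc6)cc(OCc6ccccc6)c5c(=O)c4O)ccc3O[C@@H]2COCc2ccccc2)ccc1OCc1ccccc1 | intermediate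
12 | 2,3-dehydrosilybin A, 3,5,7-trihydroxy-2-[(2R,3R)-3-(4-hydroxy-3-methoxyphenyl)-2-(hydroxymethyl)-2,3-dihydro-1,4-benzodioxin-6-yl]-4H-chromen-4-one | COc1cc([C@H]2Oc3cc(-c4oc5cc(O)cc(O)c5c(=O)c4O)ccc3O[C@@H]2CO)ccc1O | target

Total step count: 6. Longest linear sequence: 6 steps (1 → 3 → 4 → 5 → 8 → 11 → 12).

Steps most likely to fail

Step 3. Oxygen transfer from the oxo-manganese species to a styrene-type alkene passes through a benzylic radical. With the para-oxygenated ring this radical may live long enough to rotate before collapse, so leakage to the trans-epoxide and a lower enantiomeric excess are possible, and the electron-rich epoxide may open during isolation. The fallback sets out from 1 and comes back to the route at 7; it takes the C2 centre from the chiral pool and avoids the epoxide altogether. Bromine–lithium exchange on 1 (n-BuLi, THF, −78 °C), transmetallation with ClTi(Oi-Pr)3 and Felkin–Anh addition to (R)-2,3-O-isopropylideneglyceraldehyde should give the anti alcohol (S)-[4-(benzyloxy)-3-methoxyphenyl][(4R)-2,2-dimethyl-1,3-dioxolan-4-yl]methanol F1. Mitsunobu etherification with 6 (PPh3, DIAD, toluene, 0 °C) should invert the benzylic centre and give the aryl ether 3-{(R)-[4-(benzyloxy)-3-methoxyphenyl][(4R)-2,2-dimethyl-1,3-dioxolan-4-yl]methoxy}-4-fluorobenzaldehyde F2. Removal of the acetonide (80% AcOH, 40 °C) gives the diol 3-{[(1R,2R)-1-[4-(benzyloxy)-3-methoxyphenyl]-2,3-dihydroxypropyl]oxy}-4-fluorobenzaldehyde F3. Stannylene-mediated benzylation of its primary hydroxyl (Bu2SnO, toluene, reflux; then BnBr, Bu4NI) gives 7, isolated this time, which is closed to 8 with Cs2CO3 in DMF at 110 °C. Any error at the benzylic centre then appears as a separable diastereomer and not as the enantiomer.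

Step 4. The phenoxide may open the epoxide partly at the non-benzylic carbon, and the closing fluoride displacement by a secondary alkoxide that carbonate base holds at low equilibrium concentration may lag, so that prolonged heating erodes the aldehyde. The fallback sets out from 5 and comes back at 8; it separates the two events and closes the same aryl–oxygen bond by palladium catalysis instead of SNAr. Epoxide 5 is opened with 4-bromo-3-hydroxybenzaldehyde (Cs2CO3, DMF, 60 °C) to give the bromo alcohol 4-bromo-3-{[(1R,2R)-3-(benzyloxy)-1-[4-(benzyloxy)-3-methoxyphenyl]-2-hydroxypropyl]oxy}benzaldehyde F4, which is freed from any regioisomeric ether by chromatography. Intramolecular Buchwald–Hartwig etherification (Pd(OAc)2, 2-(di-tert-butylphosphino)-1,1'-binaphthyl, Cs2CO3, toluene, 70 °C) then gives 8 with retention at C2.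

Step 5. Under alkaline peroxide the 2'-phenoxide of a chalcone with a 6'-alkoxy group can close at the α-carbon (5-exo) instead of the β-carbon, diverting material toward the aurone, and unconsumed ketone can undergo Dakin oxidation. The fallback sets out from 8 and 9 and comes back at 11. The chalcone 10 is isolated after the KOH condensation and cyclodehydrogenated with I2 (cat.) in DMSO at 120 °C to the flavone 5,7-bis(benzyloxy)-2-{(2R,3R)-3-[4-(benzyloxy)-3-methoxyphenyl]-2-[(benzyloxy)methyl]-2,3-dihydro-1,4-benzodioxin-6-yl}-4H-chromen-4-one F5. C3 is then hydroxylated by epoxidation with dimethyldioxirane (acetone–CH2Cl2, 0 °C) and opening of the 2,3-epoxide with catalytic p-TsOH, giving 11.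

Further compounds
F1 | step 3 | (S)-[4-(benzyloxy)-3-methoxyphenyl][(4R)-2,2-dimethyl-1,3-dioxolan-4-yl]methanol | COc1cc([C@H](O)[C@H]2COC(C)(C)O2)ccc1OCc1ccccc1
F2 | step 3 | 3-{(R)-[4-(benzyloxy)-3-methoxyphenyl][(4R)-2,2-dimethyl-1,3-dioxolan-4-yl]methoxy}-4-fluorobenzaldehyde | COc1cc([C@@H](Oc2cc(C=O)ccc2F)[C@H]2COC(C)(C)O2)ccc1OCc1ccccc1
F3 | step 3 | 3-{[(1R,2R)-1-[4-(benzyloxy)-3-methoxyphenyl]-2,3-dihydroxypropyl]oxy}-4-fluorobenzaldehyde | COc1cc([C@@H](Oc2cc(C=O)ccc2F)[C@H](O)CO)ccc1OCc1ccccc1
F4 | step 4 | 4-bromo-3-{[(1R,2R)-3-(benzyloxy)-1-[4-(benzyloxy)-3-methoxyphenyl]-2-hydroxypropyl]oxy}benzaldehyde | COc1cc([C@@H](Oc2cc(C=O)ccc2Br)[C@H](O)COCc2ccccc2)ccc1OCc1ccccc1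
F5 | step 5 | 5,7-bis(benzyloxy)-2-{(2R,3R)-3-[4-(benzyloxy)-3-methoxyphenyl]-2-[(benzyloxy)methyl]-2,3-dihydro-1,4-benzodioxin-6-yl}-4H-chromen-4-one | COc1cc([C@H]2Oc3cc(-c4cc(=O)c5c(OCc6ccccc6)cc(OCc6ccccc6)cc5o4)ccc3O[C@@H]2COCc2ccccc2)ccc1OCc1ccccc1
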